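Each step from starting material up to tris adduct spends one reagent and gives one by-product, so whatever holds the starting material counts what was spent: one for first product, two for bis adduct, 3 for tris adduct.

| setting | Sunday's | flask |
|---|---|---|
| starting material | 0.19 M (fed, over 4.0 h) | 0.19 M (fed, over 4.0 h) |
| reagent | 0.30 M | 0.200 M |
| remark | run made earlier; the fed solution adds 0.10 times the starting volume | the fed solution adds 0.10 times the starting volume |
| time |  | 4.0 d |

Sunday's run (percent of the starting material charged)

| time / h | starting material / % | tris adduct / % |
|---|---|---|
| 1.33 | 8.1 | 14.4 |
| 3.00 | 20.5 | 34.4 |
| 6.00 | 34.9 | 38.5 |
| 10.0 | 34.8 | 38.9 |

(standard deviation of a reading: 0.5 percentage points)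

- every charge counts on the volume at the start, and the solution that is fed holds the whole dose
- the numbers in the tables scatter by 0.5 percentage points (one standard deviation)
- what may be going on: reagent -> decomposition product; reagent + first product -> bis adduct + by-product; reagent + bis adduct -> tris adduct + by-product; starting material + reagent -> first product + by-product
- percentages count the whole charge, also what has not yet gone in
- the reaction counts as stopped when no species that holds the starting material changes by six tenths of a point or more over the second half of the time

1. the state of affairs at 4.0 d: stopped, and by what, or still going (it is still moving / forward and back rates have come level / all of the starting material has reacted / the reagent has run out first)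
2. how much of the starting material has reacted by 4.0 d
3. how much tris adduct there is at 4.0 d, in percent of the starting material charged

What does a reacted starting material cost? In Sunday's run starting material reads 34.9%, then 34.8%, a change smaller than the scatter of 0.5 percentage points. Read that plateau as the end of Sunday's 1.58 equivalents of reagent, and dividing them by the fraction reacted gives 2.42. Call this the demand: reagent spent per starting material reacted, the curve replaced by its mean.

Is the mean fair? At 1.33 h Sunday's run had reacted 25.1%. Reading everything but tris adduct as first product, then as bis adduct, brackets the early demand between 2.15 and 2.57, and the mean lies inside.

Does this flask's charge reach? It holds 1.05 equivalents, less than the demand, so reagent is the limiting reagent, and I reckon 43.4% reacted. At Sunday's tris share of what reacted, 59.4%, that makes 25.8% tris adduct.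

The forecast says the reagent has run out first, with 49% reacted, more than mine, and 23.5% tris adduct, less than mine: “The flask stops through reagent exhaustion”.

In the flask, the reagent has run out first: at 4.00 d reagent stands at 0% of its charge, with 47.6% reacted and 21.2% tris adduct, so the flask's demand is 2.21, below the 2.42 read from Sunday's run.

reagent → decomposition product (k = 1.60 × 10⁻⁷ s⁻¹); reagent + first product → bis adduct + by-product (k = 0.00890 L mol⁻¹ s⁻¹); reagent + bis adduct → tris adduct + by-product (k = 0.00340 L mol⁻¹ s⁻¹); starting material + reagent → first product + by-product (k = 0.00410 L mol⁻¹ s⁻¹) With reagent as charged, first product has a half-life of 0.11 h by its step, about half the 0.23 h of starting material. The flask ends with 11.2% first product and 15.1% bis adduct beside 52% starting material. The neighbour flask with 0.421 equiv of reagent reacted 24.6%, a demand of 1.71.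

(Readings and results were computed with constants of no real substance; the scatter is artificial.)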